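**Retrosynthetic overview**

1. The lactone (the only ring made; both arenes are bought in) comes from the C2-symmetric (2R,3R)-diol 8 by double dehydrogenation through hydroxy aldehyde 9 and lactol 10, as in secoisolariciresinol → lactol → matairesinol.
2. Diol 8 comes from bis-imide 7 by hydride removal of both auxiliaries.
3. Bis-imide 7 comes from two molecules of imide 4 by oxidative enolate homocoupling, which forms the C8–C8′ bond and both stereocentres in one step (stand-in for the 8–8′ radical coupling of lignan biosynthesis).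
4. Imide 4 comes from acid 1 and (S)-oxazolidinone 2.

Assumption: (−)-cubebininolide is the (3R,4R)-trans lactone encoded by the given SMILES; acid 1 and oxazolidinone 2 are bought.

**Route**

Step 1
Reactants: 1 3-(3,4,5-trimethoxyphenyl)propanoic acid; 2 (S)-4-isopropyl-1,3-oxazolidin-2-one
Product: 4 (4S)-4-isopropyl-3-[3-(3,4,5-trimethoxyphenyl)propanoyl]-1,3-oxazolidin-2-one, via mixed pivalic anhydride 3 (not isolated)
Conditions: PivCl (1.1 equiv), Et3N (2.5 equiv), THF, −20 °C, 1 h; then LiCl (1.1 equiv), 2, −20 °C → rt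
Reagents that add atoms: none
Why: Mixed-anhydride N-acylation of an oxazolidinone (LiCl/Et3N variant), in which the LiCl-activated oxazolidinone attacks the unhindered carbonyl of 3 and pivalate leaves; no stereocentre is formed and the auxiliary centre is untouched.

Step 2
Reactants: 4 (4S)-4-isopropyl-3-[3-(3,4,5-trimethoxyphenyl)propanoyl]-1,3-oxazolidin-2-one (two molecules per molecule of product)
Product: 7 3,3′-[(2R,3R)-2,3-bis(3,4,5-trimethoxybenzyl)butanedioyl]bis[(4S)-4-isopropyl-1,3-oxazolidin-2-one], via lithium Z-enolate 5 (not isolated), via trichlorotitanium enolate 6 (not isolated)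
Conditions: LiN(iPr)2 (commercial solution, 1.1 equiv), THF, −78 °C, 1 h; then TiCl4 (1.1 equiv), −78 °C → rt
Reagents that add atoms: none
Why: Oxidative enolate homocoupling of an Evans-type imide: the chelated Z-enolate 5 is transmetalated to 6, one-electron oxidation by tetravalent titanium (which becomes trivalent titanium) joins two α-carbons, and each carbon bonds on the face opposite the isopropyl group of its (S)-auxiliary, which sets both new centres R; the minor (R,S) and (S,S) dimers are diastereomers of 7 and are removed by chromatography or crystallisation.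

Step 3
Reactants: 7 3,3′-[(2R,3R)-2,3-bis(3,4,5-trimethoxybenzyl)butanedioyl]bis[(4S)-4-isopropyl-1,3-oxazolidin-2-one]
Product: 8 (2R,3R)-2,3-bis(3,4,5-trimethoxybenzyl)butane-1,4-diol
Conditions: LiBH4 (4 equiv), THF, 0 °C → rt; aqueous work-up
Reagents that add atoms: none
Why: Reductive cleavage of N-acyl oxazolidinones by LiBH4, in which hydride attacks the exocyclic imide carbonyls and gives both primary alcohols plus recoverable auxiliary; the conditions are not enolising, so the R,R centres are kept.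

Step 4
Reactants: 8 (2R,3R)-2,3-bis(3,4,5-trimethoxybenzyl)butane-1,4-diol
Product: 11 (−)-cubebininolide [(3R,4R)-3,4-bis(3,4,5-trimethoxybenzyl)dihydrofuran-2(3H)-one], via hydroxy aldehyde 9 (not isolated), via lactol 10 (not isolated)
Conditions: Cu(MeCN)4OTf (5 mol %), 4,4′-dimethoxy-2,2′-bipyridine (5 mol %), ABNO (9-azabicyclo[3.3.1]nonane N-oxyl, 1 mol %), N-methylimidazole (10 mol %), MeCN, air, rt
Reagents that add atoms: none
Why: Cu/nitroxyl aerobic oxidative lactonisation (Stahl oxidation) that copies the dehydrogenase sequence: one of the two homotopic CH2OH groups is oxidised to aldehyde 9, which closes to lactol 10 and is oxidised again to the lactone; C2 symmetry makes the choice of hydroxyl irrelevant and neither stereocentre is touched, so the trans (3R,4R) lactone results.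

**Compound list**

1 | 3-(3,4,5-trimethoxyphenyl)propanoic acid | COc1cc(CCC(=O)O)cc(OC)c1OC | starting material
2 | (S)-4-isopropyl-1,3-oxazolidin-2-one | CC(C)[C@H]1COC(=O)N1 | starting material
3 | 3-(3,4,5-trimethoxyphenyl)propanoic pivalic anhydride | COc1cc(CCC(=O)OC(=O)C(C)(C)C)cc(OC)c1OC | intermediate
4 | (4S)-4-isopropyl-3-[3-(3,4,5-trimethoxyphenyl)propanoyl]-1,3-oxazolidin-2-one | COc1cc(CCC(=O)N2[C@@H](C(C)C)COC2=O)cc(OC)c1OC | intermediate
5 | lithium (Z)-enolate of 4 | COc1cc(C/C=C(\O[Li])N2[C@@H](C(C)C)COC2=O)cc(OC)c1OC | intermediate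
6 | trichlorotitanium (Z)-enolate of 4 | COc1cc(C/C=C(\O[Ti](Cl)(Cl)Cl)N2[C@@H](C(C)C)COC2=O)cc(OC)c1OC | intermediate
7 | 3,3′-[(2R,3R)-2,3-bis(3,4,5-trimethoxybenzyl)butanedioyl]bis[(4S)-4-isopropyl-1,3-oxazolidin-2-one] | COc1cc(C[C@@H](C(=O)N2[C@@H](C(C)C)COC2=O)[C@@H](Cc2cc(OC)c(OC)c(OC)c2)C(=O)N2[C@@H](C(C)C)COC2=O)cc(OC)c1OC | intermediate
8 | (2R,3R)-2,3-bis(3,4,5-trimethoxybenzyl)butane-1,4-diol | COc1cc(C[C@@H](CO)[C@H](CO)Cc2cc(OC)c(OC)c(OC)c2)cc(OC)c1OC | intermediate
9 | (2R,3R)-4-hydroxy-2,3-bis(3,4,5-trimethoxybenzyl)butanal | COc1cc(C[C@@H](CO)[C@H](C=O)Cc2cc(OC)c(OC)c(OC)c2)cc(OC)c1OC | intermediate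
10 | (3R,4R)-3,4-bis(3,4,5-trimethoxybenzyl)tetrahydrofuran-2-ol (anomer mixture) | COc1cc(C[C@H]2COC(O)[C@@H]2Cc2cc(OC)c(OC)c(OC)c2)cc(OC)c1OC | intermediate
11 | (−)-cubebininolide, (3R,4R)-3,4-bis(3,4,5-trimethoxybenzyl)dihydrofuran-2(3H)-one | COc1cc(C[C@H]2COC(=O)[C@@H]2Cc2cc(OC)c(OC)c(OC)c2)cc(OC)c1OC | target

**Step count**

Total steps: 4. Longest linear sequence: 4.

**Steps most likely to fail, with fallbacks**

Step 2 (highest risk). The yield may be moderate, enolate 5 can self-condense or be chlorinated, and facial control may be incomplete. The fallback sets out from 4 and comes back at 11; it makes the second carbon–carbon bond by alkylation instead of dimerisation, so steps 3 and 4 are not needed. Deprotonation of 4 with NaN(SiMe3)2 in THF at −78 °C and alkylation with tert-butyl bromoacetate (Evans alkylation, same facial bias as in step 2) gives tert-butyl (3R)-4-[(4S)-4-isopropyl-2-oxo-1,3-oxazolidin-3-yl]-4-oxo-3-(3,4,5-trimethoxybenzyl)butanoate F1. LiBH4 in THF removes the auxiliary and gives tert-butyl (3R)-4-hydroxy-3-(3,4,5-trimethoxybenzyl)butanoate F2. TsOH in toluene at 80 °C closes this to (4R)-4-(3,4,5-trimethoxybenzyl)dihydrofuran-2(3H)-one F3. Its lithium enolate (LiN(SiMe3)2, THF, −78 °C) is alkylated by 3,4,5-trimethoxybenzyl bromide anti to the C4 substituent, which gives 11.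

Step 4. The copper catalyst may be inhibited, or aldehyde 9 may partly epimerise before it closes. The fallback sets out from 8 and comes back at 11; it replaces the direct dehydrogenation by protection, oxidation and lactonisation. NaH (1 equiv) and TBSCl in THF silylate one of the two equivalent hydroxyls and give (2R,3R)-4-[(tert-butyldimethylsilyl)oxy]-2,3-bis(3,4,5-trimethoxybenzyl)butan-1-ol F4. TEMPO (cat.) and PhI(OAc)2 in MeCN–H2O oxidise the free CH2OH to (2R,3R)-4-[(tert-butyldimethylsilyl)oxy]-2,3-bis(3,4,5-trimethoxybenzyl)butanoic acid F5. Aqueous HCl in THF removes the silyl group and the hydroxy acid lactonises to 11.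

Step 3. On these α-branched imides hydride may open the oxazolidinone ring instead of cleaving the exocyclic bond, or the reduction may stop part-way. The fallback sets out from 7 and comes back at 8; it separates auxiliary removal from reduction. LiOH/H2O2 in THF–H2O at 0 °C cleaves both auxiliaries and gives (2R,3R)-2,3-bis(3,4,5-trimethoxybenzyl)butanedioic acid F6. BH3·SMe2 in THF (0 °C → rt) reduces the diacid to 8.

**Further compounds**

F1 | step 2 | tert-butyl (3R)-4-[(4S)-4-isopropyl-2-oxo-1,3-oxazolidin-3-yl]-4-oxo-3-(3,4,5-trimethoxybenzyl)butanoate | COc1cc(C[C@H](CC(=O)OC(C)(C)C)C(=O)N2[C@@H](C(C)C)COC2=O)cc(OC)c1OC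
F2 | step 2 | tert-butyl (3R)-4-hydroxy-3-(3,4,5-trimethoxybenzyl)butanoate | COc1cc(C[C@H](CC(=O)OC(C)(C)C)CO)cc(OC)c1OC
F3 | step 2 | (4R)-4-(3,4,5-trimethoxybenzyl)dihydrofuran-2(3H)-one | COc1cc(C[C@H]2COC(=O)C2)cc(OC)c1OC
F4 | step 4 | (2R,3R)-4-[(tert-butyldimethylsilyl)oxy]-2,3-bis(3,4,5-trimethoxybenzyl)butan-1-ol | COc1cc(C[C@@H](CO[Si](C)(C)C(C)(C)C)[C@H](CO)Cc2cc(OC)c(OC)c(OC)c2)cc(OC)c1OC
F5 | step 4 | (2R,3R)-4-[(tert-butyldimethylsilyl)oxy]-2,3-bis(3,4,5-trimethoxybenzyl)butanoic acid | COc1cc(C[C@@H](CO[Si](C)(C)C(C)(C)C)[C@H](C(=O)O)Cc2cc(OC)c(OC)c(OC)c2)cc(OC)c1OC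
F6 | step 3 | (2R,3R)-2,3-bis(3,4,5-trimethoxybenzyl)butanedioic acid | COc1cc(C[C@@H](C(=O)O)[C@@H](Cc2cc(OC)c(OC)c(OC)c2)C(=O)O)cc(OC)c1OC
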